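**Retrosynthetic overview**
1. The crotonoyl ketone is made last from a C-7 formyl group (alkenylchromium addition, then oxidation). The exo-methylene lactone comes from a phosphonoacetate ester by intramolecular Michael addition onto a cycloheptenone, then olefination with formaldehyde.
2. The cycloheptenone comes from ring-closing metathesis of an acyclic 1,8-diene.
3. The diene comes from the key intermolecular carbonyl allylation: a chiral (Z)-γ-alkoxyallylborane adds to α-quaternary aldehyde 9, forming the C8–C8a bond and both oxygenated stereocentres.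
4. Aldehyde 9 comes from (R)-β-methyl-γ-butyrolactone by α-hydroxylation and enolate alkylation anti to the methyl group (C-6/C-7 relationship).
5. Ring order: seven-membered carbocycle first (metathesis), γ-lactone second (Michael closure).

Assumption: lactone 1 and anhydride 14 are bought as single enantiomers; "(−)-Ipc2BOMe" is the B-methoxydiisopinocampheylborane made from (+)-α-pinene; bicyclic compounds use cyclohepta[b]furan numbering (O1, C2, C3, C3a, C4–C8, C8a).

**Route**

Step 1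
Reactants: 1 (R)-4-methyldihydrofuran-2(3H)-one
Product: 2 (3R,4S)-3-hydroxy-4-methyldihydrofuran-2(3H)-one
Conditions: KN(SiMe3)2, THF, −78 °C; 3-phenyl-2-(phenylsulfonyl)oxaziridine, −78 °C; then AcOH
Reagents that add atoms: 3-phenyl-2-(phenylsulfonyl)oxaziridine, O=S(=O)(c1ccccc1)N1OC1c1ccccc1
Why: Davis enolate hydroxylation delivers oxygen anti to the 4-methyl group (trans product), and because this centre is made planar again in step 3 any cis epimer is equally usable.

Step 2
Reactants: 2 (3R,4S)-3-hydroxy-4-methyldihydrofuran-2(3H)-one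
Product: 3 (3R,4S)-3-(benzyloxy)-4-methyldihydrofuran-2(3H)-one
Conditions: BnOC(=NH)CCl3, TfOH (cat.), CH2Cl2/cyclohexane, 0 °C to rt
Reagents that add atoms: benzyl 2,2,2-trichloroacetimidate, N=C(OCc1ccccc1)C(Cl)(Cl)Cl
Why: Acid-catalysed imidate benzylation protects the α-hydroxy lactone without base, so the lactone is neither opened nor eliminated.

Step 3
Reactants: 3 (3R,4S)-3-(benzyloxy)-4-methyldihydrofuran-2(3H)-one
Product: 4 (3R,4S)-3-(benzyloxy)-3-[(benzyloxy)methyl]-4-methyldihydrofuran-2(3H)-one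
Conditions: LiN(i-Pr)2, THF, −78 °C; BnOCH2Cl, −78 to −20 °C
Reagents that add atoms: benzyl chloromethyl ether, ClCOCc1ccccc1
Why: Lactone enolate alkylation in which the electrophile enters anti to the adjacent methyl group, so the new CH2O carbon is trans and the oxygen cis to the methyl, which fixes the quaternary centre (C-7 of the target) relative to C-6.

Step 4
Reactants: 4 (3R,4S)-3-(benzyloxy)-3-[(benzyloxy)methyl]-4-methyldihydrofuran-2(3H)-one
Product: 5 (3R,4S)-3-hydroxy-3-(hydroxymethyl)-4-methyldihydrofuran-2(3H)-one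
Conditions: H2 (1 atm), Pd/C, EtOAc, rt
Reagents that add atoms: none
Why: Hydrogenolysis removes both benzyl ethers at a stage where no alkene is yet present.

Step 5
Reactants: 5 (3R,4S)-3-hydroxy-3-(hydroxymethyl)-4-methyldihydrofuran-2(3H)-one
Product: 6 (5R,9S)-2,2,9-trimethyl-1,3,7-trioxaspiro[4.4]nonan-6-one
Conditions: Me2C(OMe)2, PPTS (cat.), CH2Cl2, rt
Reagents that add atoms: 2,2-dimethoxypropane, COC(C)(C)OC
Why: Ketalisation closes the primary/tertiary 1,2-diol to a five-membered acetonide that masks the tertiary alcohol through all later basic and oxidative steps.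

Step 6
Reactants: 6 (5R,9S)-2,2,9-trimethyl-1,3,7-trioxaspiro[4.4]nonan-6-one
Product: 7 (4R)-4-[(2S)-1-hydroxypropan-2-yl]-N-methoxy-N,2,2-trimethyl-1,3-dioxolane-4-carboxamide
Conditions: MeNH(OMe)·HCl, AlMe3, CH2Cl2, 0 °C to rt
Reagents that add atoms: N,O-dimethylhydroxylamine hydrochloride, CNOC.Cl
Why: Weinreb aminolysis with the aluminium amide opens the hindered lactone regiospecifically, giving an amide that can be reduced to the aldehyde and freeing the primary alcohol.

Step 7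
Reactants: 7 hydroxy Weinreb amide
Product: 8 (4R)-4-[(2S)-1-{[tert-butyl(dimethyl)silyl]oxy}propan-2-yl]-N-methoxy-N,2,2-trimethyl-1,3-dioxolane-4-carboxamide
Conditions: TBSCl, imidazole, DMF, 0 °C to rt
Reagents that add atoms: tert-butyldimethylsilyl chloride, CC(C)(C)[Si](C)(C)Cl
Why: Silylation of the primary alcohol stops relactonisation and masks this carbon until the vinyl ketone unit is built.

Step 8
Reactants: 8 silyl ether Weinreb amide
Product: 9 (4R)-4-[(2S)-1-{[tert-butyl(dimethyl)silyl]oxy}propan-2-yl]-2,2-dimethyl-1,3-dioxolane-4-carbaldehyde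
Conditions: i-Bu2AlH, THF, −78 °C; then H2O
Reagents that add atoms: none
Why: Weinreb amide reduction stops at the chelated tetrahedral intermediate and releases the aldehyde on work-up, and the α-carbon is quaternary so it cannot epimerise.

Step 9
Reactants: 10 prop-2-en-1-ol
Product: 11 3-(methoxymethoxy)prop-1-ene
Conditions: MeOCH2Cl, i-Pr2NEt, CH2Cl2, 0 °C to rt
Reagents that add atoms: chloromethyl methyl ether, COCCl
Why: O-alkylation with the chloromethyl ether gives the allyl MOM ether needed for directed allylic lithiation.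

Step 10
Reactants: 9 aldehyde; 11 3-(methoxymethoxy)prop-1-ene
Product: 13 (1S,2R)-1-{(4R)-4-[(2S)-1-{[tert-butyl(dimethyl)silyl]oxy}propan-2-yl]-2,2-dimethyl-1,3-dioxolan-4-yl}-2-(methoxymethoxy)but-3-en-1-ol, via allylborane 12 (not isolated)
Conditions: 11, s-BuLi, THF, −78 °C; (−)-Ipc2BOMe; BF3·OEt2; 9, −78 °C; then NaOH, H2O2, 0 °C to rt
Reagents that add atoms: none
Why: Brown asymmetric γ-alkoxyallylboration (carbonyl allylation through a closed chair transition state), in which the Z-enol ether geometry gives the syn diol monoether and the isopinocampheyl groups from (+)-α-pinene direct attack to the Si face of the aldehyde, setting the carbinol (S) and the ether carbon (R).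

Step 11
Reactants: 13 syn alcohol; 14 (2S)-2-methylbutanoic anhydride
Product: 15 (1S,2R)-1-{(4R)-4-[(2S)-1-{[tert-butyl(dimethyl)silyl]oxy}propan-2-yl]-2,2-dimethyl-1,3-dioxolan-4-yl}-2-(methoxymethoxy)but-3-en-1-yl (2S)-2-methylbutanoate
Conditions: 14 (1.5 equiv), DMAP, Et3N, CH2Cl2, rt to 40 °C
Reagents that add atoms: none
Why: DMAP-catalysed acyl transfer from the enantiopure anhydride esterifies the hindered secondary alcohol without a ketene pathway, so the side-chain stereocentre is kept.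

Step 12
Reactants: 15 silyl ether ester
Product: 16 (1S,2R)-1-{(4R)-4-[(2S)-1-hydroxypropan-2-yl]-2,2-dimethyl-1,3-dioxolan-4-yl}-2-(methoxymethoxy)but-3-en-1-yl (2S)-2-methylbutanoate
Conditions: HF·pyridine, pyridine, THF, 0 °C to rt
Reagents that add atoms: none
Why: Buffered fluoride desilylation frees the primary alcohol while the acetonide, MOM ether and ester stay intact.

Step 13
Reactants: 16 primary alcohol
Product: 17 (1S,2R)-1-{(4R)-2,2-dimethyl-4-[(2R)-1-oxopropan-2-yl]-1,3-dioxolan-4-yl}-2-(methoxymethoxy)but-3-en-1-yl (2S)-2-methylbutanoate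
Conditions: Dess–Martin periodinane, CH2Cl2, 0 °C to rt
Reagents that add atoms: none
Why: Dess–Martin oxidation is neutral and fast, so the α-methyl aldehyde is formed without epimerisation and is used crude.

Step 14
Reactants: 17 aldehyde
Product: 18 (1S,2R)-1-{(4R)-4-[(2S,3RS)-3-hydroxypent-4-en-2-yl]-2,2-dimethyl-1,3-dioxolan-4-yl}-2-(methoxymethoxy)but-3-en-1-yl (2S)-2-methylbutanoate
Conditions: CH2=CHMgBr, THF, −78 °C; then H2O
Reagents that add atoms: vinylmagnesium bromide, C=C[Mg]Br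
Why: Grignard 1,2-addition is far faster at the aldehyde than at the hindered ester at −78 °C, and the new carbinol centre (epimer mixture) is removed by oxidation in step 16.

Step 15
Reactants: 18 diene
Product: 19 (5R,6S,7RS,10R,11S)-7-hydroxy-10-(methoxymethoxy)-2,2,6-trimethyl-1,3-dioxaspiro[4.6]undec-8-en-11-yl (2S)-2-methylbutanoate
Conditions: second-generation Grubbs catalyst RuCl2(=CHPh)(PCy3)(H2IMes) (5 mol %), CH2Cl2 (2 mM), 40 °C
Reagents that add atoms: none
Why: Ring-closing olefin metathesis of the two terminal vinyl groups forms the seven-membered carbocycle with loss of ethene, helped by the quaternary centre in the tether.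

Step 16
Reactants: 19 cycloheptenol
Product: 20 (5R,6R,10R,11S)-10-(methoxymethoxy)-2,2,6-trimethyl-7-oxo-1,3-dioxaspiro[4.6]undec-8-en-11-yl (2S)-2-methylbutanoate
Conditions: Dess–Martin periodinane, CH2Cl2, rt
Reagents that add atoms: none
Why: Dess–Martin oxidation of the allylic alcohol converts both carbinol epimers into the single cycloheptenone that will act as Michael acceptor.

Step 17
Reactants: 20 MOM ether enone
Product: 21 (5R,6R,10R,11S)-10-hydroxy-2,2,6-trimethyl-7-oxo-1,3-dioxaspiro[4.6]undec-8-en-11-yl (2S)-2-methylbutanoate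
Conditions: TMSOTf, 2,2′-bipyridyl, CH2Cl2, 0 °C; then H2O
Reagents that add atoms: none
Why: Silyl triflate/bipyridyl acetal cleavage activates the unhindered formaldehyde acetal through a pyridinium-type intermediate that is hydrolysed on work-up, while the hindered spiro ketal (which must stay on so the tertiary alcohol cannot add across the enone), the ester and the enone are left alone.

Step 18
Reactants: 21 γ-hydroxy enone; 22 2-(diethoxyphosphoryl)acetic acid
Product: 23 (5R,6R,10R,11S)-10-{[(diethoxyphosphoryl)acetyl]oxy}-2,2,6-trimethyl-7-oxo-1,3-dioxaspiro[4.6]undec-8-en-11-yl (2S)-2-methylbutanoate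
Conditions: 22, DCC, DMAP (cat.), CH2Cl2, 0 °C to rt
Reagents that add atoms: none
Why: Steglich esterification attaches the phosphonoacetate to the only free hydroxyl, placing the nucleophilic carbon five atoms from the enone β-carbon.

Step 19
Reactants: 23 phosphonoacetate enone
Product: 25 acetonide of (3aS,6R,7R,8S,8aR)-7-hydroxy-7-(hydroxymethyl)-6-methyl-3-methylidene-2,5-dioxooctahydro-2H-cyclohepta[b]furan-8-yl (2S)-2-methylbutanoate, via phosphono lactone 24 (not isolated)
Conditions: KOt-Bu (1.05 equiv), THF, 0 °C; then (CH2O)n, 0 °C to rt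
Reagents that add atoms: formaldehyde (from paraformaldehyde), C=O
Why: Intramolecular 5-exo Michael addition followed by Horner–Wadsworth–Emmons olefination with formaldehyde, in which the ester tether can only deliver carbon to the face carrying the C-8a oxygen, so the lactone is cis-fused and C-3a is set.

Step 20
Reactants: 25 methylidene lactone acetonide
Product: 26 (3aS,6R,7R,8S,8aR)-7-hydroxy-7-(hydroxymethyl)-6-methyl-3-methylidene-2,5-dioxooctahydro-2H-cyclohepta[b]furan-8-yl (2S)-2-methylbutanoate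
Conditions: AcOH/H2O (4:1), 40 °C
Reagents that add atoms: none
Why: Mild acid hydrolysis of the ketal frees the primary/tertiary diol under conditions the methylidene lactone, ester and β-hydroxy ketone tolerate.

Step 21
Reactants: 26 diol
Product: 27 (3aS,6R,7S,8S,8aR)-7-formyl-7-hydroxy-6-methyl-3-methylidene-2,5-dioxooctahydro-2H-cyclohepta[b]furan-8-yl (2S)-2-methylbutanoate
Conditions: IBX, DMSO, rt
Reagents that add atoms: none
Why: IBX oxidation converts the primary alcohol into the aldehyde without cleaving the 1,2-diol and cannot touch the tertiary alcohol.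

Step 22
Reactants: 27 α-hydroxy aldehyde; 28 (E)-1-bromoprop-1-ene
Product: 29 (3aS,6R,7R,8S,8aR)-7-hydroxy-7-[(1RS,2E)-1-hydroxybut-2-en-1-yl]-6-methyl-3-methylidene-2,5-dioxooctahydro-2H-cyclohepta[b]furan-8-yl (2S)-2-methylbutanoate
Conditions: 28, CrCl2, NiCl2 (cat.), DMSO, rt; then H2O
Reagents that add atoms: none
Why: Nozaki–Hiyama–Kishi alkenylation, in which the alkenylchromium reagent adds only to the aldehyde (not to ketone, lactone or ester) with retention of the E geometry, and the new carbinol centre is removed in the last step.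

Step 23
Reactants: 29 allylic alcohol
Product: 30 (3aS,6R,7S,8S,8aR)-7-[(2E)-but-2-enoyl]-7-hydroxy-6-methyl-3-methylidene-2,5-dioxooctahydro-2H-cyclohepta[b]furan-8-yl (2S)-2-methylbutanoate (target)
Conditions: IBX, DMSO, rt
Reagents that add atoms: none
Why: IBX oxidation of the secondary allylic alcohol gives the enone without glycol cleavage next to the tertiary alcohol and without base that could trigger retro-aldol or conjugate addition.

**Compound list**

1 | (R)-4-methyldihydrofuran-2(3H)-one | O=C1C[C@@H](C)CO1 | starting material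
2 | (3R,4S)-3-hydroxy-4-methyldihydrofuran-2(3H)-one (OH trans to CH3) | O1C[C@H](C)[C@@H](O)C1=O | intermediate
3 | (3R,4S)-3-(benzyloxy)-4-methyldihydrofuran-2(3H)-one | O1C[C@H](C)[C@@H](OCc2ccccc2)C1=O | intermediate
4 | (3R,4S)-3-(benzyloxy)-3-[(benzyloxy)methyl]-4-methyldihydrofuran-2(3H)-one (CH2OBn trans to CH3) | O1C[C@H](C)[C@@](OCc2ccccc2)(COCc2ccccc2)C1=O | intermediate
5 | (3R,4S)-3-hydroxy-3-(hydroxymethyl)-4-methyldihydrofuran-2(3H)-one | O1C[C@H](C)[C@@](O)(CO)C1=O | intermediate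
6 | (5R,9S)-2,2,9-trimethyl-1,3,7-trioxaspiro[4.4]nonan-6-one | O1C[C@H](C)[C@@](O2)(COC2(C)C)C1=O | intermediate
7 | (4R)-4-[(2S)-1-hydroxypropan-2-yl]-N-methoxy-N,2,2-trimethyl-1,3-dioxolane-4-carboxamide | OC[C@H](C)[C@@](O1)(COC1(C)C)C(=O)N(C)OC | intermediate
8 | (4R)-4-[(2S)-1-{[tert-butyl(dimethyl)silyl]oxy}propan-2-yl]-N-methoxy-N,2,2-trimethyl-1,3-dioxolane-4-carboxamide | CC(C)(C)[Si](C)(C)OC[C@H](C)[C@@](O1)(COC1(C)C)C(=O)N(C)OC | intermediate
9 | (4R)-4-[(2S)-1-{[tert-butyl(dimethyl)silyl]oxy}propan-2-yl]-2,2-dimethyl-1,3-dioxolane-4-carbaldehyde | CC(C)(C)[Si](C)(C)OC[C@H](C)[C@@](O1)(COC1(C)C)C=O | intermediate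
10 | prop-2-en-1-ol | OCC=C | starting material
11 | 3-(methoxymethoxy)prop-1-ene | C=CCOCOC | intermediate
12 | [(Z)-3-(methoxymethoxy)prop-2-en-1-yl]diisopinocampheylborane (isopinocampheyl groups from (+)-α-pinene) | COCO/C=C\CB([C@@H]1C[C@@H]2C[C@H]([C@H]1C)C2(C)C)[C@@H]1C[C@@H]2C[C@H]([C@H]1C)C2(C)C | intermediate
13 | (1S,2R)-1-{(4R)-4-[(2S)-1-{[tert-butyl(dimethyl)silyl]oxy}propan-2-yl]-2,2-dimethyl-1,3-dioxolan-4-yl}-2-(methoxymethoxy)but-3-en-1-ol | CC(C)(C)[Si](C)(C)OC[C@H](C)[C@@](O1)(COC1(C)C)[C@@H](O)[C@H](OCOC)C=C | intermediate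
14 | (2S)-2-methylbutanoic anhydride | CC[C@H](C)C(=O)OC(=O)[C@@H](C)CC | starting material
15 | (2S)-2-methylbutanoate ester of 13 | CC(C)(C)[Si](C)(C)OC[C@H](C)[C@@](O1)(COC1(C)C)[C@@H](OC(=O)[C@@H](C)CC)[C@H](OCOC)C=C | intermediate
16 | (1S,2R)-1-{(4R)-4-[(2S)-1-hydroxypropan-2-yl]-2,2-dimethyl-1,3-dioxolan-4-yl}-2-(methoxymethoxy)but-3-en-1-yl (2S)-2-methylbutanoate | OC[C@H](C)[C@@](O1)(COC1(C)C)[C@@H](OC(=O)[C@@H](C)CC)[C@H](OCOC)C=C | intermediate
17 | (1S,2R)-1-{(4R)-2,2-dimethyl-4-[(2R)-1-oxopropan-2-yl]-1,3-dioxolan-4-yl}-2-(methoxymethoxy)but-3-en-1-yl (2S)-2-methylbutanoate | O=C[C@H](C)[C@@](O1)(COC1(C)C)[C@@H](OC(=O)[C@@H](C)CC)[C@H](OCOC)C=C | intermediate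
18 | (1S,2R)-1-{(4R)-4-[(2S,3RS)-3-hydroxypent-4-en-2-yl]-2,2-dimethyl-1,3-dioxolan-4-yl}-2-(methoxymethoxy)but-3-en-1-yl (2S)-2-methylbutanoate (carbinol epimers) | C=CC(O)[C@H](C)[C@@](O1)(COC1(C)C)[C@@H](OC(=O)[C@@H](C)CC)[C@H](OCOC)C=C | intermediate
19 | (5R,6S,7RS,10R,11S)-7-hydroxy-10-(methoxymethoxy)-2,2,6-trimethyl-1,3-dioxaspiro[4.6]undec-8-en-11-yl (2S)-2-methylbutanoate | OC1[C@H](C)[C@@](O2)(COC2(C)C)[C@@H](OC(=O)[C@@H](C)CC)[C@H](OCOC)C=C1 | intermediate
20 | (5R,6R,10R,11S)-10-(methoxymethoxy)-2,2,6-trimethyl-7-oxo-1,3-dioxaspiro[4.6]undec-8-en-11-yl (2S)-2-methylbutanoate | O=C1[C@H](C)[C@@](O2)(COC2(C)C)[C@@H](OC(=O)[C@@H](C)CC)[C@H](OCOC)C=C1 | intermediate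
21 | (5R,6R,10R,11S)-10-hydroxy-2,2,6-trimethyl-7-oxo-1,3-dioxaspiro[4.6]undec-8-en-11-yl (2S)-2-methylbutanoate | O=C1[C@H](C)[C@@](O2)(COC2(C)C)[C@@H](OC(=O)[C@@H](C)CC)[C@H](O)C=C1 | intermediate
22 | 2-(diethoxyphosphoryl)acetic acid | CCOP(=O)(CC(=O)O)OCC | starting material
23 | (5R,6R,10R,11S)-10-{[(diethoxyphosphoryl)acetyl]oxy}-2,2,6-trimethyl-7-oxo-1,3-dioxaspiro[4.6]undec-8-en-11-yl (2S)-2-methylbutanoate | O=C1[C@H](C)[C@@](O2)(COC2(C)C)[C@@H](OC(=O)[C@@H](C)CC)[C@H](OC(=O)CP(=O)(OCC)OCC)C=C1 | intermediate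
24 | cis-fused 3-(diethoxyphosphoryl) lactone: 25 with CH–P(O)(OEt)2 at C-3 in place of C=CH2 (C-3 epimers) | CCOP(=O)(OCC)C1C(=O)O[C@@H]2[C@H]1CC(=O)[C@H](C)[C@@](O3)(COC3(C)C)[C@H]2OC(=O)[C@@H](C)CC | intermediate
25 | isopropylidene acetal (7-O and 7-CH2O) of (3aS,6R,7R,8S,8aR)-7-hydroxy-7-(hydroxymethyl)-6-methyl-3-methylidene-2,5-dioxooctahydro-2H-cyclohepta[b]furan-8-yl (2S)-2-methylbutanoate | C=C1C(=O)O[C@@H]2[C@H]1CC(=O)[C@H](C)[C@@](O3)(COC3(C)C)[C@H]2OC(=O)[C@@H](C)CC | intermediate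
26 | (3aS,6R,7R,8S,8aR)-7-hydroxy-7-(hydroxymethyl)-6-methyl-3-methylidene-2,5-dioxooctahydro-2H-cyclohepta[b]furan-8-yl (2S)-2-methylbutanoate | C=C1C(=O)O[C@@H]2[C@H]1CC(=O)[C@H](C)[C@@](O)(CO)[C@H]2OC(=O)[C@@H](C)CC | intermediate
27 | (3aS,6R,7S,8S,8aR)-7-formyl-7-hydroxy-6-methyl-3-methylidene-2,5-dioxooctahydro-2H-cyclohepta[b]furan-8-yl (2S)-2-methylbutanoate | C=C1C(=O)O[C@@H]2[C@H]1CC(=O)[C@H](C)[C@@](O)(C=O)[C@H]2OC(=O)[C@@H](C)CC | intermediate
28 | (E)-1-bromoprop-1-ene | C/C=C/Br | starting material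
29 | (3aS,6R,7R,8S,8aR)-7-hydroxy-7-[(1RS,2E)-1-hydroxybut-2-en-1-yl]-6-methyl-3-methylidene-2,5-dioxooctahydro-2H-cyclohepta[b]furan-8-yl (2S)-2-methylbutanoate | C=C1C(=O)O[C@@H]2[C@H]1CC(=O)[C@H](C)[C@@](O)(C(O)/C=C/C)[C@H]2OC(=O)[C@@H](C)CC | intermediate
30 | (3aS,6R,7S,8S,8aR)-7-[(2E)-but-2-enoyl]-7-hydroxy-6-methyl-3-methylidene-2,5-dioxooctahydro-2H-cyclohepta[b]furan-8-yl (2S)-2-methylbutanoate | C=C1C(=O)O[C@@H]2[C@H]1CC(=O)[C@H](C)[C@@](O)(C(=O)/C=C/C)[C@H]2OC(=O)[C@@H](C)CC | target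

**Totals**

Total step count: 23. Longest linear sequence: 22 steps (steps 1–8 and 10–23; step 9 is a one-step side branch).

**Steps most likely to fail, with fallbacks**

Step 10 (alkoxyallylboration). The aldehyde is α-quaternary and hindered, and the reagent must override the substrate's own (small, opposite) facial bias. Fallback, from 9 back to 13: aldehyde 9 is combined with the dibutylboron enolate of (S)-4-benzyl-3-[(methoxymethoxy)acetyl]oxazolidin-2-one (n-Bu2BOTf, Et3N, CH2Cl2, −78 to 0 °C; auxiliary-controlled syn-glycolate aldol) to give the syn-aldol imide F1. LiBH4 (Et2O, trace H2O, 0 °C) removes the auxiliary and gives the 1,3-diol F2. The primary hydroxyl is oxidised selectively (TEMPO cat., PhI(OAc)2, CH2Cl2) to the β-hydroxy aldehyde F3. Non-basic Lombardo methylenation (Zn, CH2Br2, TiCl4, THF) then gives 13.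

Step 17 (MOM removal beside the acetonide). If the ketal does not survive, the free tertiary alcohol can add across the enone. Fallback, from 19 back to 23, which does the deprotection while no enone is present: allylic alcohol 19 is silylated (TBDPSCl, imidazole, DMF) to the silyl ether F4. HCl in MeOH (40 °C) removes both MOM and acetonide to give the triol F5. Me2C(OMe)2/PPTS re-forms only the five-membered ketal of the primary/tertiary diol, giving the mono-alcohol F6. Esterification with 22 (DCC, DMAP) gives the phosphonoacetate F7. HF·pyridine removes the silyl group to give the allylic alcohol F8, and Dess–Martin oxidation gives 23.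

Step 19 (tandem Michael/olefination). The phosphonate anion may close sluggishly, or base may damage the β-alkoxy ketone. Fallback, from 21 back to 25: alcohol 21 is esterified with allyl hydrogen malonate (DCC, DMAP) to the mixed malonate F9. Cs2CO3 in MeCN closes the softer malonate nucleophile in the same cis-selective 5-exo Michael addition, giving the allyl ester lactone F10. Pd(PPh3)4 with morpholine removes the allyl group to give the carboxy lactone F11. Decarboxylative Mannich methylenation (aqueous CH2O, Et2NH, AcOH/NaOAc) gives 25.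

**Further compounds**

F1 | step 10 | (S)-4-benzyl-3-{(2S,3S)-3-[(4R)-4-((2S)-1-{[tert-butyl(dimethyl)silyl]oxy}propan-2-yl)-2,2-dimethyl-1,3-dioxolan-4-yl]-3-hydroxy-2-(methoxymethoxy)propanoyl}oxazolidin-2-one | CC(C)(C)[Si](C)(C)OC[C@H](C)[C@@](O1)(COC1(C)C)[C@@H](O)[C@H](OCOC)C(=O)N1[C@@H](Cc2ccccc2)COC1=O
F2 | step 10 | 1,3-diol from F1 (CH2OH in place of the imide carbonyl) | CC(C)(C)[Si](C)(C)OC[C@H](C)[C@@](O1)(COC1(C)C)[C@@H](O)[C@H](OCOC)CO
F3 | step 10 | β-hydroxy aldehyde from F2 (CHO in place of CH2OH) | CC(C)(C)[Si](C)(C)OC[C@H](C)[C@@](O1)(COC1(C)C)[C@@H](O)[C@H](OCOC)C=O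
F4 | step 17 | 7-O-tert-butyldiphenylsilyl ether of 19 | CC(C)(C)[Si](c1ccccc1)(c1ccccc1)OC1[C@H](C)[C@@](O2)(COC2(C)C)[C@@H](OC(=O)[C@@H](C)CC)[C@H](OCOC)C=C1
F5 | step 17 | triol from F4 (MOM and acetonide removed, silyl ether and ester kept) | CC(C)(C)[Si](c1ccccc1)(c1ccccc1)OC1[C@H](C)[C@@](O)(CO)[C@@H](OC(=O)[C@@H](C)CC)[C@H](O)C=C1
F6 | step 17 | acetonide of F5 with the ring secondary hydroxyl free | CC(C)(C)[Si](c1ccccc1)(c1ccccc1)OC1[C@H](C)[C@@](O2)(COC2(C)C)[C@@H](OC(=O)[C@@H](C)CC)[C@H](O)C=C1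
F7 | step 17 | (diethoxyphosphoryl)acetate of F6 | CC(C)(C)[Si](c1ccccc1)(c1ccccc1)OC1[C@H](C)[C@@](O2)(COC2(C)C)[C@@H](OC(=O)[C@@H](C)CC)[C@H](OC(=O)CP(=O)(OCC)OCC)C=C1
F8 | step 17 | allylic alcohol from F7 (silyl group removed; the 7-hydroxy analogue of 23) | OC1[C@H](C)[C@@](O2)(COC2(C)C)[C@@H](OC(=O)[C@@H](C)CC)[C@H](OC(=O)CP(=O)(OCC)OCC)C=C1
F9 | step 19 | allyl malonate mixed ester of 21 | O=C1[C@H](C)[C@@](O2)(COC2(C)C)[C@@H](OC(=O)[C@@H](C)CC)[C@H](OC(=O)CC(=O)OCC=C)C=C1
F10 | step 19 | cis-fused lactone carrying an allyl ester at C-3 (C-3 epimers) | C=CCOC(=O)C1C(=O)O[C@@H]2[C@H]1CC(=O)[C@H](C)[C@@](O3)(COC3(C)C)[C@H]2OC(=O)[C@@H](C)CC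
F11 | step 19 | cis-fused lactone carrying a carboxylic acid at C-3 (C-3 epimers) | OC(=O)C1C(=O)O[C@@H]2[C@H]1CC(=O)[C@H](C)[C@@](O3)(COC3(C)C)[C@H]2OC(=O)[C@@H](C)CC
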